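A leftover of Q is enough to read the L standing beside it, and that reading is the rule I carry from flask to flask.

| setting | spring | dawn |
|---|---|---|
| Q | 0.20 M | 0.20 M |
| G | 1.10 equiv | 3.20 equiv |
| time | 30 h | 30 h |

    Q + D → L + E (k1 = 1.79 M⁻¹ h⁻¹)
    Q + D → J + E (k2 = 0.174 M⁻¹ h⁻¹)
    D + L → Z + E (k3 = 0.635 M⁻¹ h⁻¹)
    D + J → Z + E (k4 = 0.864 M⁻¹ h⁻¹)
    G ⇌ D, rate k5*(cs5 - [D]) while solid is left; crystals form when [D] > cs5 (cs5 = 0.099 M, k5 = 0.635 h⁻¹)
    D + L → D.L (k6 = 1.27 M⁻¹ h⁻¹)

- as a solid, counted per litre of solution: G
- at the start none of G is in solution
- run time (spring): 30 h

- which of these there is most of at the end, counted by the Q in it, spring (Q / D.L / L / J / Z)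
- which of these there is most of at the end, counted by the Q in it, dawn (Q / D.L / L / J / Z)
- final amount of the leader among these, as a percentage of the Q charged, in spring
- final amount of the leader among these, as a percentage of the Q charged, in dawn

Dissolved D multiplies the rates of loss of Q and of L alike, so dividing one rate by the other removes D, the dissolving of G and the time, and what remains integrates in closed form. Call q the fraction of Q left and φ = k1/(k1 + k2) = 0.911 the share of Q that goes to L. Let ρ be the selectivity factor, the constant with which D removes L over the constant with which D removes Q, 0.970. The fraction in L is then φ(q^ρ − q)/(1 − ρ).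

I reach the top of L by two ways. Setting the slope of the curve to zero puts it at q = 36.2%, with L at 34.0%. Counting hits instead, with each Q taking D at one steady rate, the chance of exactly one hit peaks at 1/e, which gives 33.5%. They part by 0.50 percentage points, and the count is the one that cheats, because L is lost more slowly than Q.

Each L or J holds one D and each Z or D.L holds two, so the D taken up is 2 times the Q lost, less L and J. With J at 4.39%, the top costs 0.891 equivalents. I assume that spring's whole charge of 1.10 equiv is taken up by the end, and that passes the top. Just past the top I let L and J stand still, so I count about 2 D for each Q lost. That leaves Q at 25.8% and the curve gives L 32.5%, so I name L the leader in spring. Dawn's 3.20 equiv is more than 2 per Q, so the charge allows the curve to run far past the top, and I assume that it does. Lost L divides as k6 to k3, which gives D.L up to 60.8%, and I name D.L the leader there.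

The forecast says L at 33% for spring and D.L at 58% for dawn, on the ground that “Q and L consume D at almost the same rate”, with Q near 26%. Its spring L stands 0.50 points above mine.

The flasks give L at 32.7% in spring and D.L at 56.4% in dawn.

Spring's 26.4% of Q reads on the curve as 32.7% of L, against 32.7% in the flask, just past the top. Dawn's 1.27% reads as 5.40%, against 5.39%, far down the falling side. A neighbour of spring charged with 0.660 equiv of G, less than the top costs, ends on the rising side with Q ahead at 49%, and its curve reads 32.2% of L against 32.2% in the flask.

(Its constants were drawn at random within sensible limits; the flask was simulated.)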